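## Structural features

The target is a p-terphenyl. Its central benzene ring (ring B) carries two 4-hydroxyphenyl rings (rings A and C) at C3 and C6, para to each other. Ring B is hexasubstituted and tetra-oxygenated: C1 and C2 bear benzoyloxy groups, C4 and C5 bear free hydroxyls. There is no stereocentre, so no stereocentres stand next to each other. The outer rings have no ortho substituents, so the two biaryl axes are not stereogenic, and a mirror plane runs through the midpoints of C1–C2 and C4–C5. The fragile groups are the two aryl benzoates (cleaved by hydroxide, alkoxide or amines) and the electron-rich catechol and phenols (oxidised by air to an ortho-quinone). The esters cannot migrate, because each is flanked by the other ester and by an aryl-bearing carbon. The real difficulty is not the carbon skeleton but telling the C1/C2 pair of oxygens from the C4/C5 pair, since a dihydroxyquinone-type precursor has a symmetry element that interchanges the two pairs. The key step uses the fact that C3 and C6 are the only ring-B carbons without oxygen. At the quinone oxidation level of ring B they are the only C–H carbons, each the β-carbon of an α-alkoxy enone, so both aryl rings can be attached by direct C–H arylation.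

## Logic of the disconnections

10 ⇒ 9. The O–H bonds of the two outer phenols and of the C4/C5 catechol are traced back to two benzyl ethers and one diphenylmethylene acetal. The forward step therefore cuts two O–CH2 bonds and two acetal C–O bonds, all benzylic, so one hydrogenolysis removes them while the C1/C2 esters stay. The gain is that every oxidation-prone phenol remains masked until the last operation. The demand is complete cleavage of a hindered acetal without touching the aryl esters.

9 ⇒ 8. The two acyl C–O bonds at C1 and C2 are cut. Acylation is placed late so that the base-labile esters meet only one further step. The demand is twofold acylation of a hindered, easily oxidised catechol, which is why 8 is acylated in the flask in which it is formed.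

8 ⇒ 7. The two acetal C–O bonds at C4 and C5 are cut, which leads back to a symmetric tetrol. This is where the two catechol halves are told apart, using one cyclic group that covers both oxygens of one half at once. The demand is that only one of two equivalent catechols reacts. No reagent can guarantee this, so the forward step is statistical and is run with a slight deficit of the acetal-forming reagent.

7 ⇒ 6. No skeletal bond is cut; two hydrogens are removed to reach the quinone level. The gain is an air-stable, acidic compound that can be purified by extraction into base. The demand on the forward step is a clean two-electron reduction and handling of 7 without oxygen.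

6 ⇒ 5. The two enolic hydroxyls are traced back to O-methyl vinylogous esters. The neutral methyl ethers are what the arylation needs, and hydroxide removes them afterwards by addition–elimination. The demand is that the benzyl ethers survive hot aqueous base, which they should.

5 ⇒ 2 + 3 (through 4). The C3–aryl and C6–aryl bonds are cut. The whole carbon skeleton then comes from a six-carbon quinone and two identical aryl units, with no prior functionalisation of the quinone at either bond-forming site. The demand is that the radical arylation runs twice and does not stop at 4.

2 ⇒ 1. The two O–CH3 bonds are cut, leading to a cheap commercial quinone. The demand is only an acid-catalysed exchange of hydroxyl for methoxyl.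

## Other disconnections considered

Alternative 1: The cut is through three ring-B bonds, C1–C2, C3–C4 and C5–C6, so that the ring is assembled from three alkynes. In the forward step the silylene-tethered bis(aryl ynol ether) A2 and di-tert-butoxyethyne A3 would be cyclotrimerised with RhCl(PPh3)3 to the benzodioxasilole A1. A rhodacyclopentadiene formed from the tethered diyne would insert A3.
- In favour: the hexasubstituted ring and all six substituents arise in one step. The two catechol halves are also born different, one as a silylene and one as a pair of tert-butyl ethers. On this point the alternative is better than the chosen plan, which must separate a statistical mixture.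
- Against: A2 is a bis(siloxyalkyne), expected to be moisture-sensitive. A3 is thermally labile and loses its tert-butyl groups to form ketenes near room temperature. Both are strongly donor-substituted alkynes, for which oxidative cyclisation at monovalent rhodium is less assured and homo-oligomerisation of A3 competes.
- Comparison: the substitution pattern reached is the same. The mechanism is metal-templated rather than a radical chain. Step economy is worse: about four steps to A2 and A3, the key step, then about four more (desilylation, benzoylation, acid removal of tert-butyl groups, hydrogenolysis), against six in the chosen plan.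

Alternative 2: The cut is through one ring-B bond between two oxygenated carbons (C4–C5), leading to a squarate-derived four-membered ring. In the forward step the hydroxycyclobutenone A4 would be heated. It should open by a four-electron electrocyclic reaction to a dienylketene, close through the ketene carbon onto the methoxy-bearing vinyl terminus, and tautomerise to the hydroquinone A5.
- In favour: ring expansions of this type are well established for fully substituted hydroquinones. The order of additions to a squaric ester fixes the substitution pattern, so no under- or over-arylation can occur; here the alternative is the equal or the better of the chosen key step. The two alkoxy groups differ, and capping the tertiary alcohol of A4 before thermolysis would distinguish all four oxygens, a deterministic answer to the desymmetrisation problem.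
- Against: A4 needs two successive organolithium additions to a squaric ester, one of them with a lithiated aryl-substituted bromo enol ether that must itself be made, roughly five steps in all. In A5 each catechol half still holds one hydroxyl and one alkyl ether. Using the differentiation would mean cleaving aryl methyl and isopropyl ethers beside benzyl ethers. The easy exit, oxidation and hydrolysis to A7, discards the differentiation.
- Comparison: the ring pattern is the same, the mechanism is pericyclic and needs no oxidant, but the route is roughly twice as long.

Alternative 3: The cut is through the two ring-B bonds between each aryl-bearing carbon and its oxygenated neighbour (C2–C3 and C5–C6). In the forward step two molecules of methyl 4-benzyloxyphenylpyruvate A6 would undergo base-mediated intermolecular and then intramolecular Claisen condensation to the dihydroxyquinone A7, which is the same compound as 6.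
- In favour: it is the most convergent plan. One building block supplies the ring and both aryl groups, no metal or oxidant is needed, the oxidation level is already correct, and it follows the biosynthetic logic.
- Against: arylpyruvate esters are largely enolised, and their enolates should prefer aldol addition to the more electrophilic ketone carbonyl of a second molecule. Aldol dimers and butenolides are therefore the expected competitors of the double Claisen path. A6 itself needs about three steps from an aromatic aldehyde through an azlactone.
- Comparison: the downstream work is identical, since A7 is 6, so the desymmetrisation problem is equal. Step count to this point is about equal (four against three). Predictability of chemoselectivity is lower than for arylation at the only two C–H sites of 2.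

Key step: step 2

Remark: the target has no stereocentre, so no stereodescriptor appears in any name or SMILES below; 2 is also sold, and where it is bought step 1 is omitted.

## Route

Step 1
Reactants: 1 2,5-dihydroxy-1,4-benzoquinone
Product: 2 2,5-dimethoxy-1,4-benzoquinone
Conditions: MeOH, H2SO4 (cat.), rt to 50 °C
Reagents that add atoms: methanol, CO
Why: Fischer-type esterification of a vinylogous carboxylic acid: methanol adds to the protonated hydroxy-enone and water is lost, and the sparingly soluble dimethyl ether should crystallise and pull the equilibrium over.

Step 2
Reactants: 2 2,5-dimethoxy-1,4-benzoquinone; 3 [4-(benzyloxy)phenyl]boronic acid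
Product: 5 2,5-bis[4-(benzyloxy)phenyl]-3,6-dimethoxy-1,4-benzoquinone, via monoaryl quinone 4 (not isolated)
Conditions: AgNO3 (0.4 equiv), K2S2O8 (6 equiv), 3 (4 equiv), CH2Cl2/H2O 1:1, rt, reagents in two charges
Reagents that add atoms: none
Why: Persulfate oxidises monovalent silver to divalent silver and sulfate radical anion, and these convert 3 into the 4-(benzyloxy)phenyl radical with loss of boric acid. The nucleophilic aryl radical adds to C3 of 2 (quinone numbering), the β-carbon of the C1 enone, so the unpaired electron lands on C2, where the methoxy donor and the C1 carbonyl acceptor stabilise it captodatively. One-electron oxidation of this adduct by divalent silver or persulfate and loss of the C3 proton restore the quinone as 4, and the same sequence at C6, remote from the first aryl group and electronically little changed, gives 5. The closest known reaction type is the silver-catalysed persulfate arylation of quinones with arylboronic acids, a boronic-acid relative of the Meerwein arylation. No ring is closed and no stereocentre is formed. Site selectivity needs no control, because C3 and C6 are the only hydrogen-bearing ring carbons of 2; what must be secured is twofold rather than single arylation, driven by excess 3 and oxidant added in two charges. Benzylic oxidation of the benzyl ethers is disfavoured by the two-phase medium at room temperature, which keeps the arylated quinone in the organic layer away from the aqueous oxidant. The methyl ethers are kept on the acceptor because the free hydroxyquinone 1 would be ionised and would be expected to bind silver as an insoluble salt.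

Step 3
Reactants: 5 2,5-bis[4-(benzyloxy)phenyl]-3,6-dimethoxy-1,4-benzoquinone
Product: 6 2,5-bis[4-(benzyloxy)phenyl]-3,6-dihydroxy-1,4-benzoquinone
Conditions: NaOH (2 M aq.), 1,4-dioxane, 80 °C; then HCl (aq.) to pH 1
Reagents that add atoms: sodium hydroxide, [Na+].[OH-]
Why: Saponification of two vinylogous esters by conjugate addition of hydroxide and loss of methoxide; benzyl ethers are inert to aqueous base. The water-soluble dianion of 6 allows neutral by-products of step 2 to be washed out before acidification precipitates 6.

Step 4
Reactants: 6 2,5-bis[4-(benzyloxy)phenyl]-3,6-dihydroxy-1,4-benzoquinone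
Product: 7 3,6-bis[4-(benzyloxy)phenyl]benzene-1,2,4,5-tetrol
Conditions: Na2S2O4, EtOAc/H2O, rt, Ar; organic layer dried and concentrated under Ar, used at once
Reagents that add atoms: none
Why: Dithionite reduction of a quinone to its hydroquinone by two electrons and two protons; nothing else in 6 is reducible under these conditions.

Step 5
Reactants: 7 3,6-bis[4-(benzyloxy)phenyl]benzene-1,2,4,5-tetrol
Product: 9 4,7-bis[4-(benzyloxy)phenyl]-2,2-diphenyl-1,3-benzodioxole-5,6-diyl dibenzoate, via mono-acetal diol 8 (not isolated)
Conditions: Ph2CCl2 (0.9 equiv), K2CO3, degassed MeCN, rt, Ar; then BzCl (3 equiv), Et3N, DMAP (cat.), 0 °C to rt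
Reagents that add atoms: dichlorodiphenylmethane, ClC(Cl)(c1ccccc1)c1ccccc1; benzoyl chloride, O=C(Cl)c1ccccc1
Why: Catechol ketalisation by double O-alkylation with a geminal dichloride closes the five-membered dioxole on one of the two equivalent catechols, statistically, which is why the reagent is kept slightly short. DMAP-catalysed acylation of the remaining catechol in the same flask then makes every component air-stable and separable by chromatography.

Step 6
Reactants: 9 4,7-bis[4-(benzyloxy)phenyl]-2,2-diphenyl-1,3-benzodioxole-5,6-diyl dibenzoate
Product: 10 4,4'',5',6'-tetrahydroxy-[1,1':4',1''-terphenyl]-2',3'-diyl dibenzoate (4,5-dihydroxy-3,6-bis(4-hydroxyphenyl)-1,2-phenylene dibenzoate)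
Conditions: H2 (1 atm), Pd(OH)2/C, EtOAc/THF, rt; filtration under Ar
Reagents that add atoms: none
Why: Catalytic hydrogenolysis cleaves the two benzyl aryl ethers and the two doubly benzylic C–O bonds of the diphenylmethylene acetal in one operation, while aryl benzoates are inert. A non-nucleophilic solvent avoids transesterification, and no hydroxyl is adjacent to an ester, so acyl migration cannot occur.

## Compound list

1 | 2,5-dihydroxy-1,4-benzoquinone | O=C1C=C(O)C(=O)C=C1O | starting material
2 | 2,5-dimethoxy-1,4-benzoquinone | COC1=CC(=O)C(OC)=CC1=O | intermediate
3 | [4-(benzyloxy)phenyl]boronic acid | OB(O)c1ccc(OCc2ccccc2)cc1 | starting material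
4 | 3-[4-(benzyloxy)phenyl]-2,5-dimethoxy-1,4-benzoquinone | COC1=CC(=O)C(OC)=C(c2ccc(OCc3ccccc3)cc2)C1=O | intermediate (not isolated)
5 | 2,5-bis[4-(benzyloxy)phenyl]-3,6-dimethoxy-1,4-benzoquinone | COC1=C(c2ccc(OCc3ccccc3)cc2)C(=O)C(OC)=C(c2ccc(OCc3ccccc3)cc2)C1=O | intermediate
6 | 2,5-bis[4-(benzyloxy)phenyl]-3,6-dihydroxy-1,4-benzoquinone | O=C1C(O)=C(c2ccc(OCc3ccccc3)cc2)C(=O)C(O)=C1c1ccc(OCc2ccccc2)cc1 | intermediate
7 | 3,6-bis[4-(benzyloxy)phenyl]benzene-1,2,4,5-tetrol | Oc1c(O)c(-c2ccc(OCc3ccccc3)cc2)c(O)c(O)c1-c1ccc(OCc2ccccc2)cc1 | intermediate
8 | 4,7-bis[4-(benzyloxy)phenyl]-2,2-diphenyl-1,3-benzodioxole-5,6-diol | Oc1c(O)c(-c2ccc(OCc3ccccc3)cc2)c2c(c1-c1ccc(OCc3ccccc3)cc1)OC(c1ccccc1)(c1ccccc1)O2 | intermediate (not isolated)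
9 | 4,7-bis[4-(benzyloxy)phenyl]-2,2-diphenyl-1,3-benzodioxole-5,6-diyl dibenzoate | O=C(Oc1c(OC(=O)c2ccccc2)c(-c2ccc(OCc3ccccc3)cc2)c2c(c1-c1ccc(OCc3ccccc3)cc1)OC(c1ccccc1)(c1ccccc1)O2)c1ccccc1 | intermediate
10 | 4,4'',5',6'-tetrahydroxy-[1,1':4',1''-terphenyl]-2',3'-diyl dibenzoate | O=C(Oc1c(OC(=O)c2ccccc2)c(-c2ccc(O)cc2)c(O)c(O)c1-c1ccc(O)cc1)c1ccccc1 | target

## Step count and least certain steps

Total step count: 6. Longest linear sequence: 6 steps (1 to 10); 3 is bought.

Step 2 (key step). The most likely failure is stalling at single arylation. The boronic acid may be consumed by competing ipso-hydroxylation and protodeboronation, and 2 is only sparingly soluble in the organic layer. Oxidative attack at the benzylic C–H bonds of the benzyl ethers is a second drain. Fallback: the C–H bonds are first turned into C–Br bonds and the aryl groups are attached by cross-coupling. From 2, bromination (Br2, AcOH, rt) should give 2,5-dibromo-3,6-dimethoxy-1,4-benzoquinone F1 by addition–elimination at the two enol-ether carbons. A twofold Suzuki–Miyaura coupling of F1 with 3 (Pd(PPh3)4, K2CO3, dioxane/H2O, 90 °C, oxidative addition of zerovalent palladium into the two C–Br bonds) then comes back to the route at 5.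

Step 5. The acetalisation cannot distinguish the two catechols of 7. Over-acetalisation of both and carry-through of unprotected material are inherent and cap the throughput near the statistical limit. Oxidation of the phenoxides by traces of oxygen and slow second acylation at the hindered hydroxyl add to this. Material that escapes acetalisation is perbenzoylated and could be returned to 6 by saponification in air. Fallback: symmetry is broken at the quinone level, where the first reaction deactivates the second.
- From 5, one equivalent of NaOH (THF/H2O, rt) should hydrolyse a single vinylogous ester, because the enolate anion formed shields the other, giving 2,5-bis[4-(benzyloxy)phenyl]-3-hydroxy-6-methoxy-1,4-benzoquinone F2.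
- Na2S2O4 reduction gives 3,6-bis[4-(benzyloxy)phenyl]-5-methoxybenzene-1,2,4-triol F3, which holds only one catechol.
- Ph2CCl2 with K2CO3 can therefore only give 4,7-bis[4-(benzyloxy)phenyl]-6-methoxy-2,2-diphenyl-1,3-benzodioxol-5-ol F4.
- Periodate oxidation of this 2-methoxyphenol (NaIO4, aq. AcOH/THF) expels methanol and gives 4,7-bis[4-(benzyloxy)phenyl]-2,2-diphenyl-1,3-benzodioxole-5,6-dione F5.
- Na2S2O4 reduction of F5 comes back to the route at 8, which is benzoylated as in the second half of step 5.

Step 4. Re-oxidation of the very electron-rich tetrol by air during phase separation and concentration would return 6 and spoil the stoichiometry of step 5. Fallback: the reduced ring is trapped as a storable derivative. From 6, reductive acetylation (Zn dust, Ac2O, NaOAc, 80 °C) should give 3,6-bis[4-(benzyloxy)phenyl]benzene-1,2,4,5-tetrayl tetraacetate F6, an air-stable solid. Acid methanolysis (HCl from AcCl in degassed MeOH/THF, Ar) immediately before use comes back to the route at 7.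

Step 6. The benzyl ethers should cleave quickly but the hindered diphenylmethylene acetal more slowly, so partial deprotection may persist. Prolonged exposure then invites oxidation of the liberated catechol during filtration. Fallback: the two kinds of protecting group are removed by ionic rather than reductive chemistry. From 9, acidolysis of the acetal (TFA, H2O, CH2Cl2, rt) should give 4,4''-bis(benzyloxy)-5',6'-dihydroxy-[1,1':4',1''-terphenyl]-2',3'-diyl dibenzoate F7. Lewis-acid debenzylation (BCl3, pentamethylbenzene, CH2Cl2, −78 °C), which aryl esters tolerate, comes back to the route at 10.

## Further compounds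

F1 | step 2 | 2,5-dibromo-3,6-dimethoxy-1,4-benzoquinone | COC1=C(Br)C(=O)C(OC)=C(Br)C1=O
F2 | step 5 | 2,5-bis[4-(benzyloxy)phenyl]-3-hydroxy-6-methoxy-1,4-benzoquinone | COC1=C(c2ccc(OCc3ccccc3)cc2)C(=O)C(O)=C(c2ccc(OCc3ccccc3)cc2)C1=O
F3 | step 5 | 3,6-bis[4-(benzyloxy)phenyl]-5-methoxybenzene-1,2,4-triol | COc1c(-c2ccc(OCc3ccccc3)cc2)c(O)c(O)c(-c2ccc(OCc3ccccc3)cc2)c1O
F4 | step 5 | 4,7-bis[4-(benzyloxy)phenyl]-6-methoxy-2,2-diphenyl-1,3-benzodioxol-5-ol | COc1c(-c2ccc(OCc3ccccc3)cc2)c2OC(c3ccccc3)(c3ccccc3)Oc2c(-c2ccc(OCc3ccccc3)cc2)c1O
F5 | step 5 | 4,7-bis[4-(benzyloxy)phenyl]-2,2-diphenyl-1,3-benzodioxole-5,6-dione | O=C1C(=O)C(c2ccc(OCc3ccccc3)cc2)=C2OC(c3ccccc3)(c3ccccc3)OC2=C1c1ccc(OCc2ccccc2)cc1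
F6 | step 4 | 3,6-bis[4-(benzyloxy)phenyl]benzene-1,2,4,5-tetrayl tetraacetate | CC(=O)Oc1c(OC(C)=O)c(-c2ccc(OCc3ccccc3)cc2)c(OC(C)=O)c(OC(C)=O)c1-c1ccc(OCc2ccccc2)cc1
F7 | step 6 | 4,4''-bis(benzyloxy)-5',6'-dihydroxy-[1,1':4',1''-terphenyl]-2',3'-diyl dibenzoate | O=C(Oc1c(OC(=O)c2ccccc2)c(-c2ccc(OCc3ccccc3)cc2)c(O)c(O)c1-c1ccc(OCc2ccccc2)cc1)c1ccccc1
A1 | alternative 1 | 4,7-bis[4-(benzyloxy)phenyl]-5,6-di-tert-butoxy-2,2-di-tert-butyl-1,3,2-benzodioxasilole | CC(C)(C)[Si]1(C(C)(C)C)Oc2c(O1)c(-c1ccc(OCc3ccccc3)cc1)c(OC(C)(C)C)c(OC(C)(C)C)c2-c1ccc(OCc2ccccc2)cc1
A2 | alternative 1 | di-tert-butylbis({[4-(benzyloxy)phenyl]ethynyl}oxy)silane | CC(C)(C)[Si](OC#Cc1ccc(OCc2ccccc2)cc1)(OC#Cc1ccc(OCc2ccccc2)cc1)C(C)(C)C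
A3 | alternative 1 | di-tert-butoxyethyne | CC(C)(C)OC#COC(C)(C)C
A4 | alternative 2 | racemic 2-[4-(benzyloxy)phenyl]-4-{(Z)-1-[4-(benzyloxy)phenyl]-2-methoxyethenyl}-4-hydroxy-3-isopropoxycyclobut-2-en-1-one | O=C1C(c2ccc(OCc3ccccc3)cc2)=C(OC(C)C)C1(O)/C(c1ccc(OCc2ccccc2)cc1)=C\OC
A5 | alternative 2 | 2,5-bis[4-(benzyloxy)phenyl]-3-isopropoxy-6-methoxybenzene-1,4-diol | Oc1c(-c2ccc(OCc3ccccc3)cc2)c(OC(C)C)c(O)c(-c2ccc(OCc3ccccc3)cc2)c1OC
A6 | alternative 3 | methyl 3-[4-(benzyloxy)phenyl]-2-oxopropanoate | COC(=O)C(=O)Cc1ccc(OCc2ccccc2)cc1
A7 | alternative 3 | 2,5-bis[4-(benzyloxy)phenyl]-3,6-dihydroxy-1,4-benzoquinone | O=C1C(O)=C(c2ccc(OCc3ccccc3)cc2)C(=O)C(O)=C1c1ccc(OCc2ccccc2)cc1
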